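2.95 was the number I began from: it is how many X stood in the flask for each Z, 59 mM against 20.0 mM, so in the capture of Z by X into D, X stood in excess over Z.

| flask | G | J | Z | X | remark |
|---|---|---|---|---|---|
| eta | 0.20 M | 1 equiv | 10 mol% | 59 mM | run made earlier |
| delta | 0.20 M | 1.5 equiv | 10 mol% | 59 mM | run made earlier |
| beta | 0.20 M | 2 equiv | 20 mol% | 59 mM | run made earlier |
| flask | 0.20 M | 2.00 equiv | 10 mol% | 59 mM |  |

| run | time / min | E / % | G / % |
|---|---|---|---|
| eta | 4.00 | 4.1 | 83.3 |
| eta | 12.0 | 10.2 | 62.8 |
| eta | 20.0 | 12.5 | 51.5 |
| eta | 30.0 | 14.6 | 45.1 |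
| eta | 50.0 | 16.5 | 38.4 |
| eta | 60.0 | 16.5 | 38.2 |
| delta | 10.0 | 13.4 | 62.0 |
| delta | 20.0 | 19.2 | 47.0 |
| delta | 30.0 | 21.1 | 40.7 |
| delta | 40.0 | 23.3 | 37.2 |
| delta | 50.0 | 23.4 | 34.9 |
| delta | 60.0 | 24.0 | 34.2 |
| beta | 12.0 | 33.9 | 43.2 |
| beta | 25.0 | 43.8 | 28.9 |
| beta | 40.0 | 49.7 | 23.5 |
| beta | 50.0 | 51.0 | 21.5 |
| beta | 60.0 | 51.9 | 19.8 |

(standard deviation of a reading: 0.5 percentage points)

- what may be going on: Z + X <-> D; G <-> L; G + J + Z -> Z + E
- what has gone from G into another species counts as reacted, even if it can come back

- apparent order in Z when 50% of the G are converted (percent change of the rate of making E for one percent more Z charged)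
- apparent order in J when 50% of the G are converted (percent change of the rate of making E for one percent more J charged)

Each D formed costs one X, so even with the whole catalyst captured, X in the flask keeps 66.1% of its charge, and I treated the capture as pseudo-first-order, with one rate per minute.

That rate I read from the eta run, which has the flask's Z and X. E stood at 16.5% there at 60.0 min while G stood at 38.2%. I divided the rate of making E by the G and J present, first from 4.00 min to 12.0 min, then from 12.0 min to 30.0 min. G passing into L entered this division through the G actually measured. The fall gave 0.0597 min⁻¹, a rough reading, as these are differences of readings good to 0.5 percentage points.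

At fixed conversion G is the same, so one percent more J or Z gives one percent more rate directly. But the mark also comes earlier, with less Z captured. How much earlier? G reached 50% at 22.3 min in the eta run and 18.0 min in the delta run, so the time shrinks 0.533 percent per percent of J, and the flask should arrive at 15.4 min. Multiplying capture rate, arrival time and shrinkage gives 0.492, the earliness gain: the extra percent of free Z won by one percent more charge.

My doubt was that this shrinkage was measured on J, not Z. The step takes J and Z as a product, and the beta run, with 1.47 X per Z, is no clean test, so I used it for both and reckoned 1.49 for each order.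

The forecast gave 1.5 for Z and 1.45 for J, the second a little below mine, on the ground that “Reaching 50% sooner leaves more Z alive”.

The flask gave 1.5 in Z and 1.5 in J, and these equations stood behind it:

    Z + X ⇌ D (K = 400 M⁻¹, k = 1.20 M⁻¹ min⁻¹)
    G ⇌ L (K = 1.20, k = 0.0350 min⁻¹)
    G + J + Z → Z + E (k = 4.10 M⁻² min⁻¹)

At 50.0 min in the flask, the exchange between Z, X and D relaxed with a half-life of 12.6 min, far shorter than the 3.9 h that G had by the step to E, and 89.3% of the catalyst stood as D, with 10.7% as Z and E at 29.8%. Carried to twice the J, one plus the earliness gain, as a power of two, gives a factor of 2.81 on the rate, and that simulated run gave 2.86.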